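## Retrosynthetic overview

1. Atom labels: ring C1 (C=O), C2 (allyl), C3 (CH), C4 (quaternary, OMe), C5 (C–OMe), C6 (CH); side chain C7 (CHMe) and C8 (ArCH2). Enabling feature: C5(OMe)=C6–C1=O is the methyl enol ether of a 1,3-diketone, so C5 is a masked ketone, and the C4–C5 bond that joins it to the quaternary carbinol carbon C4 is an acyloin (α-alkoxy ketone) bond.
2. Key disconnection C4–C5: enantioselective intramolecular crossed aldehyde–ketone benzoin reaction of an acyclic (Z)-keto aldehyde. It forms the only carbocycle made in the route, the quaternary stereocenter C4 and the C5 oxygen in one operation.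
3. Endgame from the ketol: double O-methylation (C4–O and the C5 enolate oxygen, which fixes the enol ether regiochemistry), desilylation, and oxidation of a temporary C1 carbinol to the dienone carbonyl.
4. Keto aldehyde: the C3–C4 bond comes from a Z-alkenyllithium and a Weinreb amide. The Z geometry and the allyl group come from an anti-carbomagnesiation/iodination of a propargylic alcohol whose oxygen later becomes the C1 carbonyl oxygen. C7 comes from an oxazolidinone-auxiliary benzylation.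
5. Ring order: the aryl ring is bought (vanillin); the six-membered ring is closed once, in step 14.

Key step: step 14

Abbreviations in names: TIPS = tri(propan-2-yl)silyl; TBS = tert-butyl(dimethyl)silyl; Ar = 3-methoxy-4-(TIPS-oxy)phenyl.

Remark: which antipode of the triazolium catalyst (and which configuration of the temporary C1 carbinol) is the matched one is an assumption; the (5aS,10bR) catalyst and (R)-C1 are taken here, and the mirror-image catalyst or (S)-Alpine-Borane would be substituted if a model compound shows the opposite sense.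

## Route

Step 1
Reactants: 1 vanillin (4-hydroxy-3-methoxybenzaldehyde)
Product: 2 3-methoxy-4-(TIPS-oxy)benzaldehyde
Conditions: TIPSCl, imidazole, DMF, rt
Reagents that add atoms: chlorotri(propan-2-yl)silane, CC(C)[Si](Cl)(C(C)C)C(C)C
Why: Imidazole-promoted silylation of the phenol (silyl ether formation) installs a TIPS ether that should survive the amide bases, the organolithium and the acid-catalysed methanolysis ahead and leave with fluoride in step 16.

Step 2
Reactants: 2 3-methoxy-4-(TIPS-oxy)benzaldehyde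
Product: 3 [3-methoxy-4-(TIPS-oxy)phenyl]methanol
Conditions: NaBH4, MeOH/THF, 0 °C
Reagents that add atoms: none
Why: NaBH4 reduces the aryl aldehyde to the benzylic alcohol (hydride reduction) without touching the aryl silyl ether at 0 °C.

Step 3
Reactants: 3 [3-methoxy-4-(TIPS-oxy)phenyl]methanol
Product: 4 [4-(bromomethyl)-2-methoxyphenoxy]tri(propan-2-yl)silane
Conditions: CBr4, PPh3, CH2Cl2, 0 °C
Reagents that add atoms: tetrabromomethane, BrC(Br)(Br)Br
Why: The Appel reaction converts the benzylic alcohol into the bromide under neutral conditions that an electron-rich benzylic system tolerates.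

Step 4
Reactants: 5 (4S)-4-benzyl-3-propanoyl-1,3-oxazolidin-2-one; 4 [4-(bromomethyl)-2-methoxyphenoxy]tri(propan-2-yl)silane
Product: 7 (4S)-4-benzyl-3-[(2R)-3-Ar-2-methylpropanoyl]-1,3-oxazolidin-2-one, via sodium Z-enolate 6 (not isolated)
Conditions: NaN(SiMe3)2, THF, −78 °C; then 4, −78 to −40 °C
Reagents that add atoms: none
Why: Oxazolidinone-auxiliary enolate alkylation: the chelated sodium Z-enolate is benzylated on the face opposite the benzyl group of the auxiliary, which should set C7 as (R).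

Step 5
Reactants: 7 (4S)-4-benzyl-3-[(2R)-3-Ar-2-methylpropanoyl]-1,3-oxazolidin-2-one
Product: 8 (2R)-3-Ar-N-methoxy-N,2-dimethylpropanamide
Conditions: MeNH(OMe)·HCl, AlMe3, CH2Cl2, 0 °C to rt
Reagents that add atoms: N,O-dimethylhydroxylamine hydrochloride, CNOC.Cl
Why: Aluminium amide transamidation (Weinreb amide formation) cleaves the auxiliary at the exocyclic carbonyl under non-basic conditions, so C7 should not epimerise.

Step 6
Reactants: 9 3-(TBS-oxy)propanal; 10 ethynylmagnesium bromide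
Product: 11 rac-5-(TBS-oxy)pent-1-yn-3-ol
Conditions: THF, −78 to 0 °C; aqueous work-up
Reagents that add atoms: none
Why: Grignard 1,2-addition of the acetylide to the aldehyde gives the propargylic alcohol, racemic at this stage.

Step 7
Reactants: 11 rac-5-(TBS-oxy)pent-1-yn-3-ol
Product: 12 5-(TBS-oxy)pent-1-yn-3-one
Conditions: Dess–Martin periodinane, NaHCO3, CH2Cl2, 0 °C to rt
Reagents that add atoms: none
Why: Dess–Martin oxidation gives the alkynyl ketone under buffered, non-acidic conditions compatible with the silyl ether and the terminal alkyne.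

Step 8
Reactants: 12 5-(TBS-oxy)pent-1-yn-3-one
Product: 13 (3R)-5-(TBS-oxy)pent-1-yn-3-ol
Conditions: (R)-Alpine-Borane (B-isopinocampheyl-9-borabicyclo[3.3.1]nonane from (+)-α-pinene), THF, rt; then ethanolamine
Reagents that add atoms: none
Why: Midland reduction: the pinanyl borane transfers hydride through a cyclic boat-like transition state that places the slim ethynyl group next to the pinanyl methyl, which by analogy with simple 1-alkyn-3-ones should give the (R)-carbinol (temporary stereocenter at the future C1).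

Step 9
Reactants: 13 (3R)-5-(TBS-oxy)pent-1-yn-3-ol; 14 allylmagnesium bromide (prop-2-en-1-ylmagnesium bromide)
Product: 16 (1Z,3R)-1-iodo-2-(prop-2-en-1-yl)-5-(TBS-oxy)pent-1-en-3-ol, via alkenylmagnesium alkoxide chelate 15 (not isolated)
Conditions: CH2=CHCH2MgBr (3 equiv), CuI (10 mol %), Et2O, 0 °C to rt; then I2, THF, −20 °C
Reagents that add atoms: iodine, II
Why: Copper-catalysed anti-carbomagnesiation of a propargylic magnesium alkoxide: the allyl group adds to the alkyne carbon next to the carbinol while magnesium ends on the terminal carbon cis to the carbinol carbon in a five-membered chelate, so iodinolysis with retention should give the Z-iodide; the carbinol center is untouched.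

Step 10
Reactants: 16 (1Z,3R)-1-iodo-2-(prop-2-en-1-yl)-5-(TBS-oxy)pent-1-en-3-ol
Product: 17 (1Z,3R)-1-iodo-2-(prop-2-en-1-yl)-5-(TBS-oxy)-3-(TIPS-oxy)pent-1-ene
Conditions: TIPSOTf, 2,6-lutidine, CH2Cl2, 0 °C
Reagents that add atoms: tri(propan-2-yl)silyl trifluoromethanesulfonate, CC(C)[Si](C(C)C)(C(C)C)OS(=O)(=O)C(F)(F)F
Why: Silylation with the silyl triflate and a hindered pyridine base protects the secondary allylic alcohol as a bulky TIPS ether, chosen to resist silyl migration in step 11 and to leave with fluoride in step 16.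

Step 11
Reactants: 17 (1Z,3R)-1-iodo-2-(prop-2-en-1-yl)-5-(TBS-oxy)-3-(TIPS-oxy)pent-1-ene; 8 (2R)-3-Ar-N-methoxy-N,2-dimethylpropanamide
Product: 19 (2R,4Z,6R)-1-Ar-2-methyl-5-(prop-2-en-1-yl)-8-(TBS-oxy)-6-(TIPS-oxy)oct-4-en-3-one, via Z-alkenyllithium 18 (not isolated)
Conditions: t-BuLi (2.1 equiv), Et2O, −78 °C; then 8, −78 to −40 °C; aqueous NH4Cl
Reagents that add atoms: none
Why: Iodine–lithium exchange goes with retention of alkene geometry and the alkenyllithium acylates the Weinreb amide through a chelated tetrahedral adduct (Weinreb ketone synthesis), so over-addition and epimerisation at C7 are not expected and the Z-enone geometry needed for ring closure is carried over.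

Step 12
Reactants: 19 (2R,4Z,6R)-1-Ar-2-methyl-5-(prop-2-en-1-yl)-8-(TBS-oxy)-6-(TIPS-oxy)oct-4-en-3-one
Product: 20 (2R,4Z,6R)-1-Ar-8-hydroxy-2-methyl-5-(prop-2-en-1-yl)-6-(TIPS-oxy)oct-4-en-3-one
Conditions: camphor-10-sulfonic acid (10 mol %), MeOH/CH2Cl2, 0 °C
Reagents that add atoms: none
Why: Acid-catalysed methanolysis removes the unhindered primary TBS ether much faster than the secondary and aryl TIPS ethers (selective silyl ether cleavage).

Step 13
Reactants: 20 (2R,4Z,6R)-1-Ar-8-hydroxy-2-methyl-5-(prop-2-en-1-yl)-6-(TIPS-oxy)oct-4-en-3-one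
Product: 21 (3R,4Z,7R)-8-Ar-7-methyl-6-oxo-4-(prop-2-en-1-yl)-3-(TIPS-oxy)oct-4-enal
Conditions: Dess–Martin periodinane, NaHCO3, CH2Cl2, 0 °C
Reagents that add atoms: none
Why: Buffered Dess–Martin oxidation gives the β-silyloxy aldehyde without acid or base that could cause β-elimination or epimerise C7.

Step 14
Reactants: 21 (3R,4Z,7R)-8-Ar-7-methyl-6-oxo-4-(prop-2-en-1-yl)-3-(TIPS-oxy)oct-4-enal
Product: 23 (2S,5R)-2-[(2R)-1-Ar-propan-2-yl]-2-hydroxy-4-(prop-2-en-1-yl)-5-(TIPS-oxy)cyclohex-3-en-1-one, via Breslow intermediate 22 (not isolated)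
Conditions: (5aS,10bR)-2-(pentafluorophenyl)-5a,10b-dihydro-4H,6H-indeno[2,1-b][1,2,4]triazolo[4,3-d][1,4]oxazin-2-ium tetrafluoroborate (20 mol %), KN(SiMe3)2 (18 mol %), toluene, rt
Reagents that add atoms: none
Why: The free triazolylidene adds to the aldehyde carbon C5 to give the Breslow intermediate 22, whose nucleophilic C5 attacks the C4 ketone before the carbene is released (intramolecular crossed aldehyde–ketone benzoin reaction, a known ring-closing acyloin formation under N-heterocyclic carbene catalysis). The six-membered ring closes in the 6-exo-trig mode, C5 attacking the carbonyl carbon C4 whose oxygen stays outside the ring. The new quaternary carbinol stereocenter C4 is controlled by the chiral pocket of the aminoindanol-derived triazolylidene, chosen to deliver C5 to the Re face of the ketone. The resident (R)-silyloxy center at C1 (pseudoaxial in the forming half-chair because of A(1,2) strain with the C2 allyl group, while the bulky C7 branch sits pseudoequatorial) is expected to favour the same (S) configuration. The step needs 1,2-addition to the ketone over conjugate addition, aldehyde self-condensation and enolisation: conjugate (Stetter-type) attack at C2 would close a four-membered ring, the Z geometry of C2=C3 holds C4 within reach of C5, and the sub-stoichiometric base leaves no free amide to enolise the aldehyde or to epimerise C7.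

Step 15
Reactants: 23 (2S,5R)-2-[(2R)-1-Ar-propan-2-yl]-2-hydroxy-4-(prop-2-en-1-yl)-5-(TIPS-oxy)cyclohex-3-en-1-one
Product: 25 {[(1R,4S)-4-[(2R)-1-Ar-propan-2-yl]-4,5-dimethoxy-2-(prop-2-en-1-yl)cyclohexa-2,5-dien-1-yl]oxy}tri(propan-2-yl)silane, via dipotassium alkoxide enolate 24 (not isolated)
Conditions: KN(SiMe3)2 (2.4 equiv), THF/DMPU, −78 °C; then Me2SO4, −78 to −20 °C
Reagents that add atoms: dimethyl sulfate, COS(=O)(=O)OC
Why: Two equivalents of base should give the tertiary potassium alkoxide and the only possible enolate (C4 is quaternary, so enolisation goes to C6), and the hard electrophile in a dipolar aprotic medium should methylate both oxygens (Williamson ether synthesis and O-alkylation of a hindered potassium enolate), which places the enol ether at C5 without regiochemical ambiguity.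

Step 16
Reactants: 25 {[(1R,4S)-4-[(2R)-1-Ar-propan-2-yl]-4,5-dimethoxy-2-(prop-2-en-1-yl)cyclohexa-2,5-dien-1-yl]oxy}tri(propan-2-yl)silane
Product: 26 (1R,4S)-4-[(2R)-1-(4-hydroxy-3-methoxyphenyl)propan-2-yl]-4,5-dimethoxy-2-(prop-2-en-1-yl)cyclohexa-2,5-dien-1-ol
Conditions: Bu4NF, THF, 0 °C to rt; pH 7 buffer work-up
Reagents that add atoms: none
Why: Fluoride cleaves both silyl ethers (fluoride-mediated desilylation), the aryl ether first, under basic conditions that should spare the enol ether and the acid-labile doubly allylic carbinol.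

Step 17
Reactants: 26 (1R,4S)-4-[(2R)-1-(4-hydroxy-3-methoxyphenyl)propan-2-yl]-4,5-dimethoxy-2-(prop-2-en-1-yl)cyclohexa-2,5-dien-1-ol
Product: 27 (4S)-4-[(2R)-1-(4-hydroxy-3-methoxyphenyl)propan-2-yl]-4,5-dimethoxy-2-(prop-2-en-1-yl)cyclohexa-2,5-dien-1-one (CNP0370214.1)
Conditions: MnO2, CH2Cl2, rt
Reagents that add atoms: none
Why: MnO2 should oxidise the doubly allylic carbinol selectively (allylic alcohol oxidation) to the cross-conjugated dienone, erasing the temporary C1 stereocenter; the phenol, the allyl group and the enol ether are expected to be inert, and C4 and C7 cannot epimerise.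

## Compound list

1 | vanillin (4-hydroxy-3-methoxybenzaldehyde) | O=Cc1ccc(O)c(OC)c1 | starting material
2 | 3-methoxy-4-(TIPS-oxy)benzaldehyde | O=Cc1ccc(O[Si](C(C)C)(C(C)C)C(C)C)c(OC)c1 | intermediate
3 | [3-methoxy-4-(TIPS-oxy)phenyl]methanol | OCc1ccc(O[Si](C(C)C)(C(C)C)C(C)C)c(OC)c1 | intermediate
4 | [4-(bromomethyl)-2-methoxyphenoxy]tri(propan-2-yl)silane | BrCc1ccc(O[Si](C(C)C)(C(C)C)C(C)C)c(OC)c1 | intermediate
5 | (4S)-4-benzyl-3-propanoyl-1,3-oxazolidin-2-one | CCC(=O)N1C(=O)OC[C@@H]1Cc1ccccc1 | starting material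
6 | sodium (1Z)-1-[(4S)-4-benzyl-2-oxo-1,3-oxazolidin-3-yl]prop-1-en-1-olate | [Na+].C/C=C(\[O-])N1C(=O)OC[C@@H]1Cc1ccccc1 | intermediate
7 | (4S)-4-benzyl-3-[(2R)-3-Ar-2-methylpropanoyl]-1,3-oxazolidin-2-one | C[C@H](Cc1ccc(O[Si](C(C)C)(C(C)C)C(C)C)c(OC)c1)C(=O)N1C(=O)OC[C@@H]1Cc1ccccc1 | intermediate
8 | (2R)-3-Ar-N-methoxy-N,2-dimethylpropanamide | CON(C)C(=O)[C@H](C)Cc1ccc(O[Si](C(C)C)(C(C)C)C(C)C)c(OC)c1 | intermediate
9 | 3-(TBS-oxy)propanal | O=CCCO[Si](C)(C)C(C)(C)C | starting material
10 | ethynylmagnesium bromide | C#C[Mg]Br | starting material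
11 | rac-5-(TBS-oxy)pent-1-yn-3-ol | C#CC(O)CCO[Si](C)(C)C(C)(C)C | intermediate
12 | 5-(TBS-oxy)pent-1-yn-3-one | C#CC(=O)CCO[Si](C)(C)C(C)(C)C | intermediate
13 | (3R)-5-(TBS-oxy)pent-1-yn-3-ol | C#C[C@H](O)CCO[Si](C)(C)C(C)(C)C | intermediate
14 | allylmagnesium bromide (prop-2-en-1-ylmagnesium bromide) | C=CC[Mg]Br | starting material
15 | (5R)-4-(prop-2-en-1-yl)-5-[2-(TBS-oxy)ethyl]-2,5-dihydro-1,2-oxamagnesole (cyclic alkenylmagnesium alkoxide) | C=CCC1=C[Mg]O[C@@H]1CCO[Si](C)(C)C(C)(C)C | intermediate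
16 | (1Z,3R)-1-iodo-2-(prop-2-en-1-yl)-5-(TBS-oxy)pent-1-en-3-ol | I/C=C(/CC=C)\[C@H](O)CCO[Si](C)(C)C(C)(C)C | intermediate
17 | (1Z,3R)-1-iodo-2-(prop-2-en-1-yl)-5-(TBS-oxy)-3-(TIPS-oxy)pent-1-ene | I/C=C(/CC=C)\[C@H](O[Si](C(C)C)(C(C)C)C(C)C)CCO[Si](C)(C)C(C)(C)C | intermediate
18 | [(1Z,3R)-2-(prop-2-en-1-yl)-5-(TBS-oxy)-3-(TIPS-oxy)pent-1-en-1-yl]lithium | [Li]/C=C(/CC=C)\[C@H](O[Si](C(C)C)(C(C)C)C(C)C)CCO[Si](C)(C)C(C)(C)C | intermediate
19 | (2R,4Z,6R)-1-Ar-2-methyl-5-(prop-2-en-1-yl)-8-(TBS-oxy)-6-(TIPS-oxy)oct-4-en-3-one | C[C@H](Cc1ccc(O[Si](C(C)C)(C(C)C)C(C)C)c(OC)c1)C(=O)/C=C(/CC=C)\[C@H](O[Si](C(C)C)(C(C)C)C(C)C)CCO[Si](C)(C)C(C)(C)C | intermediate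
20 | (2R,4Z,6R)-1-Ar-8-hydroxy-2-methyl-5-(prop-2-en-1-yl)-6-(TIPS-oxy)oct-4-en-3-one | C[C@H](Cc1ccc(O[Si](C(C)C)(C(C)C)C(C)C)c(OC)c1)C(=O)/C=C(/CC=C)\[C@H](O[Si](C(C)C)(C(C)C)C(C)C)CCO | intermediate
21 | (3R,4Z,7R)-8-Ar-7-methyl-6-oxo-4-(prop-2-en-1-yl)-3-(TIPS-oxy)oct-4-enal | C[C@H](Cc1ccc(O[Si](C(C)C)(C(C)C)C(C)C)c(OC)c1)C(=O)/C=C(/CC=C)\[C@H](O[Si](C(C)C)(C(C)C)C(C)C)CC=O | intermediate
22 | Breslow intermediate: enaminol from aldehyde 21 and the (5aS,10bR)-triazolylidene (C5 carries OH and the exocyclic C=C to the carbene carbon) | OC(C[C@@H](O[Si](C(C)C)(C(C)C)C(C)C)/C(CC=C)=C\C(=O)[C@H](C)Cc1ccc(O[Si](C(C)C)(C(C)C)C(C)C)c(OC)c1)=C1N(c2c(F)c(F)c(F)c(F)c2F)N=C2CO[C@H]3Cc4ccccc4[C@H]3N12 | intermediate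
23 | (2S,5R)-2-[(2R)-1-Ar-propan-2-yl]-2-hydroxy-4-(prop-2-en-1-yl)-5-(TIPS-oxy)cyclohex-3-en-1-one | C=CCC1=C[C@@](O)([C@H](C)Cc2ccc(O[Si](C(C)C)(C(C)C)C(C)C)c(OC)c2)C(=O)C[C@H]1O[Si](C(C)C)(C(C)C)C(C)C | intermediate
24 | dipotassium alkoxide enolate of 23 (C4 alkoxide, C5=C6 enolate) | [K+].[K+].C=CCC1=C[C@@]([O-])([C@H](C)Cc2ccc(O[Si](C(C)C)(C(C)C)C(C)C)c(OC)c2)C([O-])=C[C@H]1O[Si](C(C)C)(C(C)C)C(C)C | intermediate
25 | {[(1R,4S)-4-[(2R)-1-Ar-propan-2-yl]-4,5-dimethoxy-2-(prop-2-en-1-yl)cyclohexa-2,5-dien-1-yl]oxy}tri(propan-2-yl)silane | C=CCC1=C[C@@](OC)([C@H](C)Cc2ccc(O[Si](C(C)C)(C(C)C)C(C)C)c(OC)c2)C(OC)=C[C@H]1O[Si](C(C)C)(C(C)C)C(C)C | intermediate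
26 | (1R,4S)-4-[(2R)-1-(4-hydroxy-3-methoxyphenyl)propan-2-yl]-4,5-dimethoxy-2-(prop-2-en-1-yl)cyclohexa-2,5-dien-1-ol | C=CCC1=C[C@@](OC)([C@H](C)Cc2ccc(O)c(OC)c2)C(OC)=C[C@H]1O | intermediate
27 | (4S)-4-[(2R)-1-(4-hydroxy-3-methoxyphenyl)propan-2-yl]-4,5-dimethoxy-2-(prop-2-en-1-yl)cyclohexa-2,5-dien-1-one | C=CCC1=C[C@@](OC)([C@H](C)Cc2ccc(O)c(OC)c2)C(OC)=CC1=O | target

## Step count and risks

Total step count: 17. Longest linear sequence: 12 steps (steps 1–5 or steps 6–10, then steps 11–17).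

Steps most likely to fail:

Step 14 (key step). The acyl anion equivalent may fail to add to the hindered, conjugated C4 ketone, or may add with low facial selectivity if the catalyst and the C1 center are mismatched. Fallback: setting out from aldehyde 21, a reductive ketone–aldehyde coupling (pinacol ring closure) with SmI2 in THF at −78 °C forms the same C4–C5 bond through a samarium-bridged intermediate and should give the cis-diol F1, with the C4 configuration then resting on the resident C1 and C7 centers. Oxidation of the only oxidisable (secondary) carbinol of the cis-diol F1 with Dess–Martin periodinane comes back to the route at ketol 23.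

Step 15. The enolate may be methylated on carbon (C6) instead of oxygen, or the C1 silyloxy group may be lost from the enolate by β-elimination. Fallback: setting out from ketol 23, the tertiary alcohol is methylated without any enolate being formed (MeOTf, 2,6-di-tert-butyl-4-methylpyridine, CH2Cl2) to the methoxy ketone F2. The ketone is then converted into the dimethyl ketal F3 (MeOSiMe3, catalytic Me3SiOTf, CH2Cl2, −78 °C). Elimination of methanol from the dimethyl ketal F3 with Me3SiOTf and iPr2NEt comes back to the route at compound 25.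

Step 11. The Z-γ-silyloxy alkenyllithium may undergo 1,4 oxygen-to-carbon silyl migration before it is acylated, or it may act as a base towards the Weinreb amide. Fallback: setting out from Weinreb amide 8 and iodide 17, amide 8 is reduced with iBu2AlH at −78 °C to the aldehyde F4. This is coupled with iodide 17 under Nozaki–Hiyama–Kishi conditions (CrCl2, catalytic NiCl2, DMF; the alkenylchromium species keeps the alkene geometry and does not migrate silicon) to the allylic alcohol F5, formed as both carbinol epimers. Dess–Martin oxidation of the allylic alcohol F5 comes back to the route at enone 19.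

Further compounds

F1 | step 14 | (1R,2S,5R)-2-[(2R)-1-Ar-propan-2-yl]-4-(prop-2-en-1-yl)-5-(TIPS-oxy)cyclohex-3-ene-1,2-diol | C=CCC1=C[C@@](O)([C@H](C)Cc2ccc(O[Si](C(C)C)(C(C)C)C(C)C)c(OC)c2)[C@H](O)C[C@H]1O[Si](C(C)C)(C(C)C)C(C)C
F2 | step 15 | (2S,5R)-2-[(2R)-1-Ar-propan-2-yl]-2-methoxy-4-(prop-2-en-1-yl)-5-(TIPS-oxy)cyclohex-3-en-1-one | C=CCC1=C[C@@](OC)([C@H](C)Cc2ccc(O[Si](C(C)C)(C(C)C)C(C)C)c(OC)c2)C(=O)C[C@H]1O[Si](C(C)C)(C(C)C)C(C)C
F3 | step 15 | {[(1R,4S)-4-[(2R)-1-Ar-propan-2-yl]-4,5,5-trimethoxy-2-(prop-2-en-1-yl)cyclohex-2-en-1-yl]oxy}tri(propan-2-yl)silane | C=CCC1=C[C@@](OC)([C@H](C)Cc2ccc(O[Si](C(C)C)(C(C)C)C(C)C)c(OC)c2)C(OC)(OC)C[C@H]1O[Si](C(C)C)(C(C)C)C(C)C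
F4 | step 11 | (2R)-3-Ar-2-methylpropanal | O=C[C@H](C)Cc1ccc(O[Si](C(C)C)(C(C)C)C(C)C)c(OC)c1
F5 | step 11 | (2R,4Z,6R)-1-Ar-2-methyl-5-(prop-2-en-1-yl)-8-(TBS-oxy)-6-(TIPS-oxy)oct-4-en-3-ol (both C3 epimers, center left open) | C[C@H](Cc1ccc(O[Si](C(C)C)(C(C)C)C(C)C)c(OC)c1)C(O)/C=C(/CC=C)\[C@H](O[Si](C(C)C)(C(C)C)C(C)C)CCO[Si](C)(C)C(C)(C)C
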